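**Route overview**

- Retrosynthesis: the C18–O senecioate ester is cut first, then C13=C14 (olefination, with the C13–H bond from hydrogenation), then C8–O, C9–C10 and C4–C5 in a single stroke. This unravels the bicycle to an acyclic epoxy triene ketone derived from (5E,9E)-farnesylacetone.
- Enabling feature: ring A of the trans-decalin holds on quaternary C4 an equatorial oxygenated carbon (C18) on the face opposite the C10 methyl, which is where the E-methyl of a prenyl terminus ends up. The oxygen of the tertiary C8 alcohol is five atoms from C13 (O–C8–C9–C11–C12–C13), so a C13 ketone oxygen can close a six-membered ring onto a C8 cation.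
- Forward: terminal allylic oxidation, Sharpless epoxidation and silylation give the substrate; one Lewis-acid cascade then closes ring A, ring B and a temporary dihydropyran, in that order.
- The C3 hydroxyl left by the epoxide is removed, the pyran is hydrolysed to release C8–OH and the C13 ketone, the C14–C15 acid arm is attached (olefination, saponification, hydrogenation), and C18–OH is senecioylated last.
- Stereochemistry: the D-(−)-tartrate epoxidation fixes C3 and C4; inversion at C4 and chair–chair folding of the E,E-diene relay this to C4, C5, C10, C9 and C8. C13 is set under catalyst control by Ru–BINAP hydrogenation of the E-enoic acid.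

Key step: step 4

Remark: positions follow labdane numbering (C18 = oxygenated carbon on C4, C19 = methyl on C4, C20 = methyl on C10, C17 = methyl on C8, C16 = methyl on C13); the ring system belongs to the ent series.
Assumption: Ru(OAc)2(BINAP) is taken to select the same alkene face of an (E)-3-methylalk-2-enoic acid as of geraniol, so the (S)-BINAP complex (the antipode expected to turn (E)-geranic acid into (R)-citronellic acid) is written for 13R; a trial run on geranic acid fixes the antipode before step 10.
Assumption: (5E,9E)-farnesylacetone is bought as the geometrically pure isomer.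

**Route**

Step 1
Reactants: 1 (5E,9E)-farnesylacetone
Product: 2 (5E,9E,13E)-15-hydroxy-6,10,14-trimethylpentadeca-5,9,13-trien-2-one
Conditions: SeO2 (0.1 equiv), t-BuOOH (70% aq., 3 equiv), salicylic acid (0.1 equiv), CH2Cl2, 0 °C to rt, stopped before over-oxidation
Reagents that add atoms: tert-butyl hydroperoxide, CC(C)(C)OO
Why: Sharpless–Umbreit allylic oxidation (ene reaction of SeO2 at the most electron-rich and least hindered terminal trisubstituted alkene, then a [2,3]-sigmatropic shift) places the hydroxyl on the E-methyl of the prenyl terminus, the saturated ketone being inert to catalytic selenium at room temperature; no stereocentre is formed, only the 13E geometry.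

Step 2
Reactants: 2 (5E,9E,13E)-15-hydroxy-6,10,14-trimethylpentadeca-5,9,13-trien-2-one
Product: 3 (5E,9E)-12-[(2R,3R)-3-(hydroxymethyl)-3-methyloxiran-2-yl]-6,10-dimethyldodeca-5,9-dien-2-one
Conditions: Ti(OiPr)4 (10 mol %), D-(−)-diethyl tartrate (12 mol %), t-BuOOH (anhydrous, 2 equiv), 4 Å MS, CH2Cl2, −20 °C
Reagents that add atoms: tert-butyl hydroperoxide, CC(C)(C)OO
Why: Katsuki–Sharpless asymmetric epoxidation is hydroxyl-directed, so only the allylic-alcohol alkene reacts, and with D-(−)-tartrate the titanium peroxide delivers oxygen to the face that gives the (2R,3R)-oxirane (the mirror image of the (2S,3S) outcome of L-(+)-tartrate on (E)-2-methylalk-2-en-1-ols), which sets C3 and C4 of the later ring A in one operation.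

Step 3
Reactants: 3 (5E,9E)-12-[(2R,3R)-3-(hydroxymethyl)-3-methyloxiran-2-yl]-6,10-dimethyldodeca-5,9-dien-2-one
Product: 4 (5E,9E)-12-[(2R,3R)-3-{[(tert-butyldimethylsilyl)oxy]methyl}-3-methyloxiran-2-yl]-6,10-dimethyldodeca-5,9-dien-2-one
Conditions: TBSCl, imidazole, DMF, 0 °C to rt
Reagents that add atoms: tert-butyldimethylsilyl chloride, CC(C)(C)[Si](C)(C)Cl
Why: Standard imidazole-mediated silylation of a primary alcohol gives a bulky and weakly basic ether that cannot attack the activated epoxide in the next step, and no stereocentre is touched.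

Step 4
Reactants: 4 (5E,9E)-12-[(2R,3R)-3-{[(tert-butyldimethylsilyl)oxy]methyl}-3-methyloxiran-2-yl]-6,10-dimethyldodeca-5,9-dien-2-one
Product: 5 (3R,4S,5S,8S,9S,10R)-18-[(tert-butyldimethylsilyl)oxy]-8,13-epoxy-14,15-dinorlabd-12-en-3-ol (trans-decalin fused to a 2-methyl-dihydropyran through O–C8 with C12=C13; equatorial 3-OH)
Conditions: MeAlCl2 (2.2 equiv, 1 M in hexanes), CH2Cl2, −78 °C; Et3N then aq. NaHCO3 quench; Et3N-deactivated silica
Reagents that add atoms: none
Why: MeAlCl2 binds the oxirane oxygen and the C5=C10 alkene attacks tertiary C4 from the side opposite the departing C4–O bond (6-endo closure of ring A through a chair), the C10 cation is then taken by the C8=C9 alkene (6-endo, second chair, ring B) and the C8 cation by the C13 carbonyl oxygen (six-membered oxocarbenium closure forming O–C8), after which loss of a C12 proton leaves the enol ether. The closest known reaction type is the Lewis-acid epoxide-initiated cationic polyene cyclization, joined to the carbonyl-oxygen termination by which acid converts farnesylacetone into sclareol oxide. C4 is fixed by inversion at the epoxide carbon, and because the silyloxymethyl group is the E substituent of the former alkene it comes out equatorial and anti to the C10 methyl, while C3 keeps its oxygen, untouched and equatorial. C5 and C10 follow from anti addition across the E C5=C10 alkene in the chair (trans ring fusion, axial C10 methyl), and C9 and C8 from anti addition across the E C8=C9 alkene (equatorial side chain on C9, equatorial oxygen and axial methyl on C8). The step needs opening at C4 and not at C3, propagation without early proton loss, and termination by oxygen; these are secured by the tertiary nature of every cationic site, the two E-trisubstituted alkenes, the non-participating silyl ether and the 1,5 relation of the ketone oxygen to C8, with more than two equivalents of Lewis acid because the ketone holds one.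

Step 5
Reactants: 5 (3R,4S,5S,8S,9S,10R)-18-[(tert-butyldimethylsilyl)oxy]-8,13-epoxy-14,15-dinorlabd-12-en-3-ol
Product: 7 O-[(3R,4S,5S,8S,9S,10R)-18-[(tert-butyldimethylsilyl)oxy]-8,13-epoxy-14,15-dinorlabd-12-en-3-yl] S-methyl carbonodithioate, via sodium xanthate salt 6 (not isolated)
Conditions: NaH, imidazole (cat.), THF, 0 °C to reflux; CS2, reflux; MeI, rt
Reagents that add atoms: carbon disulfide, S=C=S; iodomethane, CI
Why: Xanthate formation (first half of the Barton–McCombie deoxygenation) takes place at the only free hydroxyl under basic conditions that the acid-labile enol ether and the silyl ether tolerate, the enol ether meanwhile keeping the C13 carbonyl and the C8 oxygen masked, and no stereocentre changes.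

Step 6
Reactants: 7 O-[(3R,4S,5S,8S,9S,10R)-18-[(tert-butyldimethylsilyl)oxy]-8,13-epoxy-14,15-dinorlabd-12-en-3-yl] S-methyl carbonodithioate
Product: 8 (4S,5S,8S,9S,10R)-18-[(tert-butyldimethylsilyl)oxy]-8,13-epoxy-14,15-dinorlabd-12-ene
Conditions: Bu3SnH (2 equiv), AIBN (0.2 equiv), toluene, 110 °C
Reagents that add atoms: none
Why: Barton–McCombie radical deoxygenation (stannyl radical addition to the thiocarbonyl sulfur, β-scission to the secondary C3 radical, hydrogen transfer from Bu3SnH) deletes the C3 carbinol centre once it has relayed the chirality, and the enol ether, the silyl ether and the five ring stereocentres are inert to the radical chain.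

Step 7
Reactants: 8 (4S,5S,8S,9S,10R)-18-[(tert-butyldimethylsilyl)oxy]-8,13-epoxy-14,15-dinorlabd-12-ene
Product: 10 (4S,5S,8S,9S,10R)-8,18-dihydroxy-14,15-dinorlabdan-13-one, via silyl hydroxy ketone 9 (not isolated)
Conditions: 1 M aq. HCl, THF, rt to 40 °C; NaHCO3 before concentration
Reagents that add atoms: water, O
Why: Acid-catalysed enol-ether hydrolysis (C12 protonation, hydration of the oxocarbenium ion at C13, opening of the hemiketal) breaks the O–C13 bond and never the O–C8 bond, so C8 keeps its configuration and appears as the tertiary alcohol, while the same aqueous acid removes the primary silyl ether.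

Step 8
Reactants: 10 (4S,5S,8S,9S,10R)-8,18-dihydroxy-14,15-dinorlabdan-13-one; 11 triethyl phosphonoacetate
Product: 12 ethyl (4S,5S,8S,9S,10R,13E)-8,18-dihydroxylabd-13-en-15-oate
Conditions: (EtO)2P(O)CH2CO2Et (5 equiv), NaH (4.5 equiv), THF, 0 °C; then 10, rt to 60 °C; chromatography
Reagents that add atoms: triethyl phosphonoacetate (11), CCOC(=O)CP(=O)(OCC)OCC
Why: Horner–Wadsworth–Emmons olefination of the methyl ketone with the preformed sodium phosphonate (no free hydride, so both hydroxyls stay protonated and neither oxa-Michael addition from C8–O nor transesterification is invited) should give mainly the 13E ester, from which the minor 13Z isomer is to be removed by chromatography; no stereocentre is formed.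

Step 9
Reactants: 12 ethyl (4S,5S,8S,9S,10R,13E)-8,18-dihydroxylabd-13-en-15-oate
Product: 13 (4S,5S,8S,9S,10R,13E)-8,18-dihydroxylabd-13-en-15-oic acid
Conditions: LiOH·H2O (5 equiv), THF–MeOH–H2O, 50 °C; then 1 M HCl to pH 3 at 0 °C
Reagents that add atoms: lithium hydroxide, [Li+].[OH-]
Why: Saponification of the only ester present proceeds by acyl–oxygen cleavage, the trisubstituted enoate keeps its E geometry under aqueous hydroxide, and the brief cold acidification does not endanger the tertiary alcohol.

Step 10
Reactants: 13 (4S,5S,8S,9S,10R,13E)-8,18-dihydroxylabd-13-en-15-oic acid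
Product: 14 (4S,5S,8S,9S,10R,13R)-8,18-dihydroxylabdan-15-oic acid
Conditions: Ru(OAc)2[(S)-BINAP] (1 mol %), H2 (100 atm), MeOH, 25 °C
Reagents that add atoms: none
Why: Noyori carboxylate-directed asymmetric hydrogenation binds the substrate to divalent ruthenium as its carboxylate and reduces the C13=C14 alkene within the chelate, so the BINAP antipode together with the pure E geometry decides the face and gives 13R under catalyst control, the ring stereocentres being three or more bonds away and the hydroxyls mere spectators.

Step 11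
Reactants: 14 (4S,5S,8S,9S,10R,13R)-8,18-dihydroxylabdan-15-oic acid; 15 3-methylbut-2-enoyl chloride (senecioyl chloride)
Product: 17 (4S,5S,8S,9S,10R,13R)-8-hydroxy-18-[(3-methylbut-2-enoyl)oxy]labdan-15-oic acid (CNP0293742.1), via mixed anhydride 16 (not isolated)
Conditions: senecioyl chloride (2.5 equiv), pyridine, DMAP (0.1 equiv), CH2Cl2, 0 °C to rt; then THF–sat. aq. NaHCO3, rt; acidify to pH 3
Reagents that add atoms: 3-methylbut-2-enoyl chloride (15), CC(C)=CC(=O)Cl; water, O
Why: Pyridine/DMAP-mediated O-acylation (nucleophilic acyl substitution) esterifies the primary C18 hydroxyl while the tertiary C8 hydroxyl is too hindered to react, the carboxyl group is carried as a mixed anhydride that the bicarbonate work-up hydrolyses back to the acid, and pyridine in place of a trialkylamine avoids the vinylketene path that would move the senecioyl double bond out of conjugation; no stereocentre is affected.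

**Compound list**

1 | (5E,9E)-6,10,14-trimethylpentadeca-5,9,13-trien-2-one ((5E,9E)-farnesylacetone) | CC(C)=CCC/C(C)=C/CC/C(C)=C/CCC(C)=O | starting material
2 | (5E,9E,13E)-15-hydroxy-6,10,14-trimethylpentadeca-5,9,13-trien-2-one | OC/C(C)=C/CC/C(C)=C/CC/C(C)=C/CCC(C)=O | intermediate
3 | (5E,9E)-12-[(2R,3R)-3-(hydroxymethyl)-3-methyloxiran-2-yl]-6,10-dimethyldodeca-5,9-dien-2-one | OC[C@@]1(C)O[C@@H]1CC/C(C)=C/CC/C(C)=C/CCC(C)=O | intermediate
4 | (5E,9E)-12-[(2R,3R)-3-{[(tert-butyldimethylsilyl)oxy]methyl}-3-methyloxiran-2-yl]-6,10-dimethyldodeca-5,9-dien-2-one | CC(C)(C)[Si](C)(C)OC[C@@]1(C)O[C@@H]1CC/C(C)=C/CC/C(C)=C/CCC(C)=O | intermediate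
5 | (3R,4S,5S,8S,9S,10R)-18-[(tert-butyldimethylsilyl)oxy]-8,13-epoxy-14,15-dinorlabd-12-en-3-ol | CC(C)(C)[Si](C)(C)OC[C@@]1(C)[C@H](O)CC[C@]2(C)[C@@H]1CC[C@]3(C)OC(C)=CC[C@@H]23 | intermediate
6 | sodium O-[(3R,4S,5S,8S,9S,10R)-18-[(tert-butyldimethylsilyl)oxy]-8,13-epoxy-14,15-dinorlabd-12-en-3-yl] carbonodithioate | CC(C)(C)[Si](C)(C)OC[C@@]1(C)[C@H](OC(=S)[S-])CC[C@]2(C)[C@@H]1CC[C@]3(C)OC(C)=CC[C@@H]23.[Na+] | intermediate (not isolated)
7 | O-[(3R,4S,5S,8S,9S,10R)-18-[(tert-butyldimethylsilyl)oxy]-8,13-epoxy-14,15-dinorlabd-12-en-3-yl] S-methyl carbonodithioate | CC(C)(C)[Si](C)(C)OC[C@@]1(C)[C@H](OC(=S)SC)CC[C@]2(C)[C@@H]1CC[C@]3(C)OC(C)=CC[C@@H]23 | intermediate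
8 | (4S,5S,8S,9S,10R)-18-[(tert-butyldimethylsilyl)oxy]-8,13-epoxy-14,15-dinorlabd-12-ene | CC(C)(C)[Si](C)(C)OC[C@@]1(C)CCC[C@]2(C)[C@@H]1CC[C@]3(C)OC(C)=CC[C@@H]23 | intermediate
9 | (4S,5S,8S,9S,10R)-18-[(tert-butyldimethylsilyl)oxy]-8-hydroxy-14,15-dinorlabdan-13-one | CC(C)(C)[Si](C)(C)OC[C@@]1(C)CCC[C@]2(C)[C@@H]1CC[C@](C)(O)[C@H]2CCC(C)=O | intermediate (not isolated)
10 | (4S,5S,8S,9S,10R)-8,18-dihydroxy-14,15-dinorlabdan-13-one | OC[C@@]1(C)CCC[C@]2(C)[C@@H]1CC[C@](C)(O)[C@H]2CCC(C)=O | intermediate
11 | triethyl phosphonoacetate | CCOC(=O)CP(=O)(OCC)OCC | starting material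
12 | ethyl (4S,5S,8S,9S,10R,13E)-8,18-dihydroxylabd-13-en-15-oate | OC[C@@]1(C)CCC[C@]2(C)[C@@H]1CC[C@](C)(O)[C@H]2CC/C(C)=C/C(=O)OCC | intermediate
13 | (4S,5S,8S,9S,10R,13E)-8,18-dihydroxylabd-13-en-15-oic acid | OC[C@@]1(C)CCC[C@]2(C)[C@@H]1CC[C@](C)(O)[C@H]2CC/C(C)=C/C(=O)O | intermediate
14 | (4S,5S,8S,9S,10R,13R)-8,18-dihydroxylabdan-15-oic acid | OC[C@@]1(C)CCC[C@]2(C)[C@@H]1CC[C@](C)(O)[C@H]2CC[C@@H](C)CC(=O)O | intermediate
15 | 3-methylbut-2-enoyl chloride (senecioyl chloride) | CC(C)=CC(=O)Cl | starting material
16 | (4S,5S,8S,9S,10R,13R)-8-hydroxy-18-[(3-methylbut-2-enoyl)oxy]labdan-15-oic 3-methylbut-2-enoic anhydride | CC(C)=CC(=O)OC[C@@]1(C)CCC[C@]2(C)[C@@H]1CC[C@](C)(O)[C@H]2CC[C@@H](C)CC(=O)OC(=O)C=C(C)C | intermediate (not isolated)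
17 | (4S,5S,8S,9S,10R,13R)-8-hydroxy-18-[(3-methylbut-2-enoyl)oxy]labdan-15-oic acid (CNP0293742.1) | CC(C)=CC(=O)OC[C@@]1(C)CCC[C@]2(C)[C@@H]1CC[C@](C)(O)[C@H]2CC[C@@H](C)CC(=O)O | target

**Step count**

Total steps: 11. Longest linear sequence: 11 steps (1 to 17).

**Steps most likely to fail**

Step 4. The cascade may stall through early proton loss from the C10 or C8 cation, or the epoxide may rearrange by hydride shift before the alkene attacks, because the neighbouring silyloxy group slows ionisation at C4. Fallback, setting out from 4: the epoxide is opened homolytically with trivalent titanium (Cp2TiCl made in the flask from Cp2TiCl2 and manganese powder, collidine hydrochloride, THF, rt). The C4 radical cyclizes twice through the same chair–chair array and the C8 radical is converted to the exocyclic alkene, giving ent-3β-hydroxy-18-[(tert-butyldimethylsilyl)oxy]-14,15-dinorlabd-8(17)-en-13-one F1. In this variant the silyloxymethyl group is steered to the equatorial position by its size and not by inversion. Markovnikov hydration of the exocyclic alkene (Mn(dpm)3, PhSiH3, O2, i-PrOH), with oxygen entering from the equatorial side away from the axial C10 methyl, would give ent-3β,8-dihydroxy-18-[(tert-butyldimethylsilyl)oxy]-14,15-dinorlabdan-13-one F2. Catalytic p-TsOH in benzene at rt then cyclodehydrates this δ-hydroxy ketone to the enol ether, which returns to the route at 5.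

Step 10. Facial discrimination on a β,β-dialkyl acrylic acid may be incomplete, leaving a C13 epimer that is hard to separate, or the chosen antipode may induce the opposite sense. Fallback, setting out from the ester 12: ligated copper hydride (Cu(OAc)2, DTBM-SEGPHOS in the antipode fixed on ethyl (E)-geranate, polymethylhydrosiloxane, t-BuOH, toluene, 0 °C) performs an asymmetric 1,4-reduction to ethyl (13R)-8,18-dihydroxy-ent-labdan-15-oate F3. Hydroxyls silylated by the hydrosilane are released in the fluoride work-up. LiOH saponification then returns to the route at 14, bypassing 13.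

Step 11. Acyl transfer from the transient mixed anhydride to the C18 hydroxyl of a second molecule (oligomer formation) may compete with senecioylation, and base-induced deconjugation of the acylating agent may occur. Fallback, setting out from 14: the carboxyl group is first masked by O-alkylation (allyl bromide, Cs2CO3, DMF, rt) to give allyl (13R)-8,18-dihydroxy-ent-labdan-15-oate F4. Senecioylation of the only acylable hydroxyl (senecioyl chloride, pyridine, DMAP, CH2Cl2) gives allyl (13R)-8-hydroxy-18-[(3-methylbut-2-enoyl)oxy]-ent-labdan-15-oate F5. Deallylation with zerovalent palladium (Pd(PPh3)4, morpholine, THF, rt) leaves the senecioate untouched and returns to the route at 17.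

Further compounds
F1 | step 4 | ent-3β-hydroxy-18-[(tert-butyldimethylsilyl)oxy]-14,15-dinorlabd-8(17)-en-13-one | CC(C)(C)[Si](C)(C)OC[C@@]1(C)[C@H](O)CC[C@]2(C)[C@@H]1CCC(=C)[C@H]2CCC(C)=O
F2 | step 4 | ent-3β,8-dihydroxy-18-[(tert-butyldimethylsilyl)oxy]-14,15-dinorlabdan-13-one | CC(C)(C)[Si](C)(C)OC[C@@]1(C)[C@H](O)CC[C@]2(C)[C@@H]1CC[C@](C)(O)[C@H]2CCC(C)=O
F3 | step 10 | ethyl (13R)-8,18-dihydroxy-ent-labdan-15-oate | OC[C@@]1(C)CCC[C@]2(C)[C@@H]1CC[C@](C)(O)[C@H]2CC[C@@H](C)CC(=O)OCC
F4 | step 11 | allyl (13R)-8,18-dihydroxy-ent-labdan-15-oate | OC[C@@]1(C)CCC[C@]2(C)[C@@H]1CC[C@](C)(O)[C@H]2CC[C@@H](C)CC(=O)OCC=C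
F5 | step 11 | allyl (13R)-8-hydroxy-18-[(3-methylbut-2-enoyl)oxy]-ent-labdan-15-oate | CC(C)=CC(=O)OC[C@@]1(C)CCC[C@]2(C)[C@@H]1CC[C@](C)(O)[C@H]2CC[C@@H](C)CC(=O)OCC=C
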